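**Retrosynthetic overview**
- Attenol A ⇒ open-chain C11 ketone carrying the C7 and C14 hydroxyls; both spiroketal rings (ring A = oxolane, ring B = oxane) close together in the last step under acid, with loss of CO2 from a β-keto lactone.
- The C11–C12 bond ⇒ crossed Claisen condensation of a five-membered lactone enolate (C12–C21 plus one sacrificial carboxyl carbon) with a six-membered lactone (C1–C11).
- The six-membered lactone (ring B precursor) ⇒ Baeyer–Villiger ring expansion of a trans-2,3-disubstituted cyclopentanone, which makes the C7–O bond with retention.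
- The cyclopentanone ⇒ cyclopent-2-enone + Me2Zn + a (Z)-β,γ-unsaturated aldehyde by asymmetric conjugate addition–aldol (C6, C7, C8).
- The five-membered lactone (ring A precursor) ⇒ a 4,6-dioxo acid (from hept-6-en-2-one and succinic anhydride) by double asymmetric hydrogenation–lactonisation (C14, C16).

Assumption: (Z)-hex-3-ene-1,6-diol (1) is bought as a catalogue compound.
Labels: stereocentres are named by attenol numbering (C1 = CH2OH carbon, C11 = spiro carbon, C21 = vinyl CH2). L* in step 3 is the dipeptide phosphine 2-(Ph2P)C6H4CH=N-L-Tle-L-Tyr(O-t-Bu)-NH-n-Bu; its mirror image is used if a test protonation of enolate 5 gives (S)- instead of (R)-3-methylcyclopentanone.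

**Step 1**
Reactants: 1 (Z)-hex-3-ene-1,6-diol
Product: 2 (Z)-6-(tert-butyldimethylsilyloxy)hex-3-en-1-ol
Conditions: NaH (1.0 equiv), THF, 0 °C; TBSCl (1.0 equiv), rt
Reagents that add atoms: tert-butyldimethylsilyl chloride, CC(C)(C)[Si](C)(C)Cl
Why: Monosilylation of a symmetrical diol through its sparingly soluble monosodium alkoxide, which is silylated once (McDougal monoprotection); no stereocentre is involved and the Z-alkene is untouched.

**Step 2**
Reactants: 2 (Z)-6-(tert-butyldimethylsilyloxy)hex-3-en-1-ol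
Product: 3 (Z)-6-(tert-butyldimethylsilyloxy)hex-3-enal
Conditions: Dess–Martin periodinane, NaHCO3, CH2Cl2, 0 °C; used at once
Reagents that add atoms: none
Why: Dess–Martin oxidation is fast and, when buffered and cold, gives the skipped (Z)-β,γ-unsaturated aldehyde without migration of the double bond into conjugation.

**Step 3**
Reactants: 4 cyclopent-2-en-1-one; 3 (Z)-6-(tert-butyldimethylsilyloxy)hex-3-enal
Product: 6 (2R,3R)-2-[(1R,3Z)-6-(tert-butyldimethylsilyloxy)-1-hydroxyhex-3-en-1-yl]-3-methylcyclopentan-1-one, via methylzinc enolate 5 (not isolated)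
Conditions: Me2Zn (1.5 equiv), Cu(OTf)2 (2 mol%), L* (4 mol%), toluene, –30 °C; then 3, –78 to –40 °C; AcOH
Reagents that add atoms: dimethylzinc, C[Zn]C
Why: Tandem copper-catalysed asymmetric conjugate addition–aldol (three-component coupling), in which the chiral ligand sets C8 (R), the regiodefined zinc enolate 5 is attacked anti to the new methyl group (C7, trans) and the Zimmerman–Traxler chair of the cyclic E-enolate gives the anti aldol (C6, R), the minor C6 epimer being removed on silica.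

**Step 4**
Reactants: 6 (2R,3R)-2-[(1R,3Z)-6-(tert-butyldimethylsilyloxy)-1-hydroxyhex-3-en-1-yl]-3-methylcyclopentan-1-one
Product: 7 (2R,3R)-2-[(1R,3Z)-1,6-bis(tert-butyldimethylsilyloxy)hex-3-en-1-yl]-3-methylcyclopentan-1-one
Conditions: TBSOTf, 2,6-lutidine, CH2Cl2, –78 °C
Reagents that add atoms: tert-butyldimethylsilyl trifluoromethanesulfonate, CC(C)(C)[Si](C)(C)OS(=O)(=O)C(F)(F)F
Why: Silyl triflate with a hindered pyridine silylates the secondary β-hydroxy ketone at –78 °C faster than retro-aldol or β-elimination can occur (standard silyl ether protection).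

**Step 5**
Reactants: 7 (2R,3R)-2-[(1R,3Z)-1,6-bis(tert-butyldimethylsilyloxy)hex-3-en-1-yl]-3-methylcyclopentan-1-one
Product: 9 (5R,6R)-6-[(1R,3Z)-1,6-bis(tert-butyldimethylsilyloxy)hex-3-en-1-yl]-5-methyloxan-2-one, via silylperoxy ketal 8 (not isolated)
Conditions: Me3SiOOSiMe3 (3 equiv), SnCl4 (10 mol%), trans-cyclohexane-1,2-diamine (10 mol%), 4 Å MS, CH2Cl2, 0 °C to rt
Reagents that add atoms: bis(trimethylsilyl) peroxide, C[Si](C)(C)OO[Si](C)(C)C
Why: Baeyer–Villiger ring expansion in which the silyl peroxide adds to the ketone (Criegee adduct 8) and the more substituted C7 migrates from carbon to oxygen with retention of configuration, while the silyl peroxide/SnCl4–diamine system does not epoxidise the Z-alkene.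

**Step 6**
Reactants: 10 hept-6-en-2-one; 11 succinic anhydride (oxolane-2,5-dione)
Product: 13 4,6-dioxoundec-10-enoic acid, via lithium enolate 12 (not isolated)
Conditions: LiN(i-Pr)2 (2.1 equiv), 10 (2.1 equiv), THF, –78 °C; 11 (1.0 equiv), –78 to 0 °C; 1 M HCl
Reagents that add atoms: none
Why: Claisen-type C-acylation of the kinetic methyl-side lithium enolate 12 by the cyclic anhydride, the second equivalent of enolate deprotonating the acidic β-diketone so that it is not acylated twice.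

**Step 7**
Reactants: 13 4,6-dioxoundec-10-enoic acid
Product: 15 (5S)-5-[(2S)-2-hydroxyhept-6-en-1-yl]oxolan-2-one, via dihydroxy acid 14 (not isolated)
Conditions: RuCl2[(S)-BINAP](dmf)n (1 mol%), H2 (4 atm), MeOH, 50 °C; then TsOH (cat.), toluene, rt
Reagents that add atoms: none
Why: Proposed new method: double asymmetric hydrogenation of a 4,6-dioxoalkanoic acid with lactonisation in the same flask, reasoning that the β-diketone binds ruthenium as a six-membered O,O-chelate faster than the seven-membered keto-carboxylate chelate, the first hydride transfer gives a β-hydroxy ketone that is reduced under catalyst control to the anti (14S,16S) diol, the 4-hydroxy acid then closes to the five-membered lactone and the low H2 pressure spares the terminal alkene; the closest known reaction type is the Noyori hydrogenation of β-diketones to anti-1,3-diols and of 4-oxo esters to γ-lactones.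

**Step 8**
Reactants: 15 (5S)-5-[(2S)-2-hydroxyhept-6-en-1-yl]oxolan-2-one
Product: 16 (5S)-5-[(2S)-2-(tert-butyldimethylsilyloxy)hept-6-en-1-yl]oxolan-2-one
Conditions: TBSCl, imidazole, DMF, rt
Reagents that add atoms: tert-butyldimethylsilyl chloride, CC(C)(C)[Si](C)(C)Cl
Why: Routine imidazole-promoted silylation of the only free hydroxyl, to which the γ-lactone is inert.

**Step 9**
Reactants: 16 (5S)-5-[(2S)-2-(tert-butyldimethylsilyloxy)hept-6-en-1-yl]oxolan-2-one; 9 (5R,6R)-6-[(1R,3Z)-1,6-bis(tert-butyldimethylsilyloxy)hex-3-en-1-yl]-5-methyloxan-2-one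
Product: 18 (5S)-3-[(4R,5R,6R,8Z)-6,11-bis(tert-butyldimethylsilyloxy)-5-hydroxy-4-methylundec-8-enoyl]-5-[(2S)-2-(tert-butyldimethylsilyloxy)hept-6-en-1-yl]oxolan-2-one (C3 epimers, in equilibrium with its six-membered hemiketal), via lithium enolate 17 (not isolated)
Conditions: 16 (2.2 equiv), LiN(i-Pr)2 (2.2 equiv), THF, –78 °C; 9 (1.0 equiv), –78 to –30 °C; AcOH
Reagents that add atoms: none
Why: Crossed Claisen condensation of two lactones, in which γ-lactone enolate 17 attacks the more electrophilic six-membered lactone at C11 and opens it to the C7 alkoxide, the second equivalent of 17 trapping the product as its stabilised β-dicarbonyl enolate; the new C12 centre is lost later, so its configuration does not matter.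

**Step 10**
Reactants: 18 (5S)-3-[(4R,5R,6R,8Z)-6,11-bis(tert-butyldimethylsilyloxy)-5-hydroxy-4-methylundec-8-enoyl]-5-[(2S)-2-(tert-butyldimethylsilyloxy)hept-6-en-1-yl]oxolan-2-one
Product: 21 attenol A, via keto acid 19 (not isolated), via pentahydroxy ketone 20 (not isolated)
Conditions: LiOH, THF/MeOH/H2O, rt; then 2 M HCl to pH 1, 45 °C
Reagents that add atoms: none
Why: Saponification of the γ-lactone by acyl–oxygen cleavage (C14 untouched) and acidification give β-keto acid 19, which decarboxylates, the acid also removes the three silyl ethers, and ketone 20 undergoes thermodynamic spiroketalisation to the C11 (S) spiroketal (ring A oxygen axial on chair ring B, both ring B substituents equatorial), any bicyclic ketal isomer (attenol B) being re-equilibrated under the same acid.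

**Compound list**
1 | (Z)-hex-3-ene-1,6-diol | OCC/C=C\CCO | starting material
2 | (Z)-6-(tert-butyldimethylsilyloxy)hex-3-en-1-ol | OCC/C=C\CCO[Si](C)(C)C(C)(C)C | intermediate
3 | (Z)-6-(tert-butyldimethylsilyloxy)hex-3-enal | O=CC/C=C\CCO[Si](C)(C)C(C)(C)C | intermediate
4 | cyclopent-2-en-1-one | O=C1C=CCC1 | starting material
5 | methylzinc (R)-3-methylcyclopent-1-en-1-olate | C[Zn]OC1=C[C@H](C)CC1 | intermediate
6 | (2R,3R)-2-[(1R,3Z)-6-(tert-butyldimethylsilyloxy)-1-hydroxyhex-3-en-1-yl]-3-methylcyclopentan-1-one | O=C1CC[C@@H](C)[C@@H]1[C@H](O)C/C=C\CCO[Si](C)(C)C(C)(C)C | intermediate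
7 | (2R,3R)-2-[(1R,3Z)-1,6-bis(tert-butyldimethylsilyloxy)hex-3-en-1-yl]-3-methylcyclopentan-1-one | O=C1CC[C@@H](C)[C@@H]1[C@H](O[Si](C)(C)C(C)(C)C)C/C=C\CCO[Si](C)(C)C(C)(C)C | intermediate
8 | (2R,3R)-2-[(1R,3Z)-1,6-bis(tert-butyldimethylsilyloxy)hex-3-en-1-yl]-3-methyl-1-(trimethylsilyloxy)-1-(trimethylsilylperoxy)cyclopentane (Criegee adduct, C1 undefined) | C[Si](C)(C)OOC1(O[Si](C)(C)C)CC[C@@H](C)[C@@H]1[C@H](O[Si](C)(C)C(C)(C)C)C/C=C\CCO[Si](C)(C)C(C)(C)C | intermediate
9 | (5R,6R)-6-[(1R,3Z)-1,6-bis(tert-butyldimethylsilyloxy)hex-3-en-1-yl]-5-methyloxan-2-one | O=C1CC[C@@H](C)[C@H]([C@H](O[Si](C)(C)C(C)(C)C)C/C=C\CCO[Si](C)(C)C(C)(C)C)O1 | intermediate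
10 | hept-6-en-2-one | CC(=O)CCCC=C | starting material
11 | succinic anhydride (oxolane-2,5-dione) | O=C1CCC(=O)O1 | starting material
12 | lithium hepta-1,6-dien-2-olate | [Li]OC(=C)CCCC=C | intermediate
13 | 4,6-dioxoundec-10-enoic acid | OC(=O)CCC(=O)CC(=O)CCCC=C | intermediate
14 | (4S,6S)-4,6-dihydroxyundec-10-enoic acid | OC(=O)CC[C@H](O)C[C@@H](O)CCCC=C | intermediate
15 | (5S)-5-[(2S)-2-hydroxyhept-6-en-1-yl]oxolan-2-one | C=CCCC[C@H](O)C[C@@H]1CCC(=O)O1 | intermediate
16 | (5S)-5-[(2S)-2-(tert-butyldimethylsilyloxy)hept-6-en-1-yl]oxolan-2-one | C=CCCC[C@H](O[Si](C)(C)C(C)(C)C)C[C@@H]1CCC(=O)O1 | intermediate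
17 | lithium (5S)-5-[(2S)-2-(tert-butyldimethylsilyloxy)hept-6-en-1-yl]-4,5-dihydrofuran-2-olate | C=CCCC[C@H](O[Si](C)(C)C(C)(C)C)C[C@@H]1CC=C(O[Li])O1 | intermediate
18 | (5S)-3-[(4R,5R,6R,8Z)-6,11-bis(tert-butyldimethylsilyloxy)-5-hydroxy-4-methylundec-8-enoyl]-5-[(2S)-2-(tert-butyldimethylsilyloxy)hept-6-en-1-yl]oxolan-2-one (C3 undefined) | C=CCCC[C@H](O[Si](C)(C)C(C)(C)C)C[C@@H]1CC(C(=O)CC[C@@H](C)[C@@H](O)[C@H](O[Si](C)(C)C(C)(C)C)C/C=C\CCO[Si](C)(C)C(C)(C)C)C(=O)O1 | intermediate
19 | (6R,7R,8R,10Z)-8,13-bis(tert-butyldimethylsilyloxy)-7-hydroxy-2-[(2S,4S)-4-(tert-butyldimethylsilyloxy)-2-hydroxynon-8-en-1-yl]-6-methyl-3-oxotridec-10-enoic acid (formed as its lithium salt, C2 undefined) | C=CCCC[C@H](O[Si](C)(C)C(C)(C)C)C[C@@H](O)CC(C(=O)O)C(=O)CC[C@@H](C)[C@@H](O)[C@H](O[Si](C)(C)C(C)(C)C)C/C=C\CCO[Si](C)(C)C(C)(C)C | intermediate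
20 | (3Z,6R,7R,8R,14S,16S)-1,6,7,14,16-pentahydroxy-8-methylhenicosa-3,20-dien-11-one | C=CCCC[C@H](O)C[C@@H](O)CCC(=O)CC[C@@H](C)[C@@H](O)[C@H](O)C/C=C\CCO | intermediate
21 | attenol A | C=CCCC[C@H](O)C[C@@H]1CC[C@@]2(CC[C@@H](C)[C@H]([C@H](O)C/C=C\CCO)O2)O1 | target

**Step count and risks**
Total steps: 10. Longest linear sequence: 7 (steps 1, 2, 3, 4, 5, 9, 10).

Step 3 (conjugate addition–aldol). The risks are isomerisation of aldehyde 3 to the conjugated enal, a modest anti:syn ratio at C6, and the enantioselectivity of methyl addition to a five-membered enone. The fallback sets out from 4 and moves alkene formation to after the ring expansion.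
- The same copper-catalysed methyl addition is run, but enolate 5 is trapped with the non-isomerisable 3-(benzyloxy)propanal to give (2R,3R)-2-[(1R)-3-(benzyloxy)-1-hydroxypropyl]-3-methylcyclopentan-1-one F1.
- Silylation (TBSOTf, 2,6-lutidine) gives (2R,3R)-2-[(1R)-3-(benzyloxy)-1-(tert-butyldimethylsilyloxy)propyl]-3-methylcyclopentan-1-one F2.
- Baeyer–Villiger oxidation with mCPBA/NaHCO3 (no alkene is present yet) gives (5R,6R)-6-[(1R)-3-(benzyloxy)-1-(tert-butyldimethylsilyloxy)propyl]-5-methyloxan-2-one F3.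
- Hydrogenolysis (H2, Pd/C, EtOAc) gives (5R,6R)-6-[(1R)-1-(tert-butyldimethylsilyloxy)-3-hydroxypropyl]-5-methyloxan-2-one F4.
- Dess–Martin oxidation gives (3R)-3-(tert-butyldimethylsilyloxy)-3-[(2R,3R)-3-methyl-6-oxooxan-2-yl]propanal F5.
- A Z-selective Wittig reaction with the ylide from [3-(tert-butyldimethylsilyloxy)propyl]triphenylphosphonium bromide and NaN(SiMe3)2 (THF, –78 °C) comes back to the route at lactone 9.

Step 7 (proposed new hydrogenation–lactonisation). The risks are that the competing keto-carboxylate chelate would give the wrong sense at C14, that early lactonisation would remove the hydroxyl direction for C16, and that the terminal alkene could be reduced or isomerised. The fallback uses known chemistry and sets out from 10.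
- A boron aldol of 10 with methyl 4-oxobutanoate, using (Ipc)2BCl of the enantiomeric series that gives the (4S) alcohol (Et3N, Et2O, –78 °C; H2O2 work-up), gives methyl (4S)-4-hydroxy-6-oxoundec-10-enoate F6.
- Hydroxyl-directed anti reduction with Me4NBH(OAc)3 (MeCN/AcOH, –30 °C) gives methyl (4S,6S)-4,6-dihydroxyundec-10-enoate F7.
- Lactonisation (PPTS, toluene) comes back to the route at lactone 15.

Step 9 (crossed Claisen of two enolisable lactones). The risk is proton transfer from 9 to enolate 17, which would scramble the condensation. The fallback sets out from 9 and replaces the lactone by a far less acidic acyl donor.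
- Opening of 9 with AlMe3/MeNH(OMe)·HCl (CH2Cl2) gives (4R,5R,6R,8Z)-6,11-bis(tert-butyldimethylsilyloxy)-5-hydroxy-N-methoxy-N,4-dimethylundec-8-enamide F8.
- Silylation (TBSOTf, 2,6-lutidine) gives (4R,5R,6R,8Z)-5,6,11-tris(tert-butyldimethylsilyloxy)-N-methoxy-N,4-dimethylundec-8-enamide F9.
- Acylation of enolate 17 with this amide (THF, –78 to 0 °C) gives (5S)-5-[(2S)-2-(tert-butyldimethylsilyloxy)hept-6-en-1-yl]-3-[(4R,5R,6R,8Z)-5,6,11-tris(tert-butyldimethylsilyloxy)-4-methylundec-8-enoyl]oxolan-2-one F10.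
- The conditions of step 10 then convert it and come back to the route at 21.

**Further compounds**
F1 | step 3 | (2R,3R)-2-[(1R)-3-(benzyloxy)-1-hydroxypropyl]-3-methylcyclopentan-1-one | O=C1CC[C@@H](C)[C@@H]1[C@H](O)CCOCc1ccccc1
F2 | step 3 | (2R,3R)-2-[(1R)-3-(benzyloxy)-1-(tert-butyldimethylsilyloxy)propyl]-3-methylcyclopentan-1-one | O=C1CC[C@@H](C)[C@@H]1[C@H](O[Si](C)(C)C(C)(C)C)CCOCc1ccccc1
F3 | step 3 | (5R,6R)-6-[(1R)-3-(benzyloxy)-1-(tert-butyldimethylsilyloxy)propyl]-5-methyloxan-2-one | O=C1CC[C@@H](C)[C@H]([C@H](O[Si](C)(C)C(C)(C)C)CCOCc2ccccc2)O1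
F4 | step 3 | (5R,6R)-6-[(1R)-1-(tert-butyldimethylsilyloxy)-3-hydroxypropyl]-5-methyloxan-2-one | O=C1CC[C@@H](C)[C@H]([C@H](O[Si](C)(C)C(C)(C)C)CCO)O1
F5 | step 3 | (3R)-3-(tert-butyldimethylsilyloxy)-3-[(2R,3R)-3-methyl-6-oxooxan-2-yl]propanal | O=C1CC[C@@H](C)[C@H]([C@H](O[Si](C)(C)C(C)(C)C)CC=O)O1
F6 | step 7 | methyl (4S)-4-hydroxy-6-oxoundec-10-enoate | COC(=O)CC[C@H](O)CC(=O)CCCC=C
F7 | step 7 | methyl (4S,6S)-4,6-dihydroxyundec-10-enoate | COC(=O)CC[C@H](O)C[C@@H](O)CCCC=C
F8 | step 9 | (4R,5R,6R,8Z)-6,11-bis(tert-butyldimethylsilyloxy)-5-hydroxy-N-methoxy-N,4-dimethylundec-8-enamide | CON(C)C(=O)CC[C@@H](C)[C@@H](O)[C@H](O[Si](C)(C)C(C)(C)C)C/C=C\CCO[Si](C)(C)C(C)(C)C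
F9 | step 9 | (4R,5R,6R,8Z)-5,6,11-tris(tert-butyldimethylsilyloxy)-N-methoxy-N,4-dimethylundec-8-enamide | CON(C)C(=O)CC[C@@H](C)[C@@H](O[Si](C)(C)C(C)(C)C)[C@H](O[Si](C)(C)C(C)(C)C)C/C=C\CCO[Si](C)(C)C(C)(C)C
F10 | step 9 | (5S)-5-[(2S)-2-(tert-butyldimethylsilyloxy)hept-6-en-1-yl]-3-[(4R,5R,6R,8Z)-5,6,11-tris(tert-butyldimethylsilyloxy)-4-methylundec-8-enoyl]oxolan-2-one | C=CCCC[C@H](O[Si](C)(C)C(C)(C)C)C[C@@H]1CC(C(=O)CC[C@@H](C)[C@@H](O[Si](C)(C)C(C)(C)C)[C@H](O[Si](C)(C)C(C)(C)C)C/C=C\CCO[Si](C)(C)C(C)(C)C)C(=O)O1
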